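At 1.67 d, past the end of the feed, substrate and target in the maple and birch flasks fall short of the charge by 3.50% on average, a reading with much scatter, and I take this as substrate held on the catalyst.

| setting | maple | birch | north-west | north-east |
|---|---|---|---|---|
| substrate | 0.050 M (fed, over 30 h) | 0.050 M (fed, over 30 h) | 0.050 M (fed, over 30 h) | 0.050 M |
| coupling partner | 0.20 equiv | 0.87 equiv | 0.600 equiv | 0.150 equiv |
| free catalyst | 15 mol% | 15 mol% | 15 mol% | 15 mol% |
| impurity | 10 mM | 10 mM | 10 mM | 10 mM |
| remark | run made earlier; the fed solution adds 0.10 times the starting volume | run made earlier; the fed solution adds 0.10 times the starting volume | the fed solution adds 0.10 times the starting volume | everything together at the start, the whole solution of substrate included, so that from the start the volume is larger by 0.10 times the starting volume |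
| time |  |  | 4.0 d | 4.0 d |

| run | time / d | target / % | substrate / % |
|---|---|---|---|
| maple | 0.208 | 0 | 12 |
| maple | 0.500 | 1 | 34 |
| maple | 1.04 | 1 | 78 |
| maple | 1.67 | 3 | 93 |
| maple | 2.00 | 6 | 88 |
| maple | 3.00 | 7 | 84 |
| birch | 0.208 | 1 | 12 |
| birch | 0.333 | 1 | 22 |
| birch | 0.625 | 6 | 42 |
| birch | 1.04 | 10 | 71 |
| birch | 1.67 | 13 | 84 |
| birch | 3.00 | 17 | 77 |

(each reading ± 2 percentage points)

- every charge counts on the volume at the start, and the solution that is fed holds the whole dose
- the earlier runs were read with a standard deviation of 2 percentage points
- steps under discussion: substrate + free catalyst -> catalyst intermediate A; catalyst intermediate A <-> catalyst intermediate B; coupling partner + catalyst intermediate B -> catalyst intermediate C; catalyst intermediate C -> free catalyst + target; coupling partner -> decomposed reagent; free catalyst + impurity -> spent catalyst; coupling partner -> decomposition product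
- percentages count the whole charge, also what has not yet gone in

* which of the two ends with the higher amount of target, in percent of the substrate charged ("neither" if they lie within 2 percentage points) (north-west / north-east / neither)
* target at the end, in percent of the substrate charged, north-west
* target at the end, in percent of the substrate charged, north-east

The steps give the coupling partner two exits: coupling, which passes through held catalyst, and decomposition, which does not. Maple's last target reading, 7%, is a share of 0.350 of its partner charge. The step up from 6% lies within the scatter of 2 percentage points, so it shows no plateau and coupling may still be running, but I use this interim share as a working value, as if it were final. I freeze the odds of coupling against decomposition per unit of held catalyst, a kind of selectivity factor: 15.4, with held catalyst as a fraction of the substrate charge.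

For north-west, held catalyst should match the earlier fed runs. Birch's share is 0.195, and the mean of the two shares on its partner charge gives 16.4%. For north-east, I assume that substrate present from the start holds the whole loading. The odds then give a share of 0.698 and a target of 10.5%. I therefore expect north-west to end higher.

The forecast also says north-west, with 15% (12% to 18%) and 10% (7% to 13.5%) for north-east, noting that “the 15% charge caps it”.

The flasks give 17.1% in north-west and 9.31% in north-east.

    substrate + free catalyst → catalyst intermediate A (k = 63.0 M⁻¹ h⁻¹)
    catalyst intermediate A ⇌ catalyst intermediate B (K = 0.370, k = 0.420 h⁻¹)
    coupling partner + catalyst intermediate B → catalyst intermediate C (k = 12.0 M⁻¹ h⁻¹)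
    catalyst intermediate C → free catalyst + target (k = 0.360 h⁻¹)
    coupling partner → decomposed reagent (k = 0.00830 h⁻¹)
    free catalyst + impurity → spent catalyst (k = 33.0 M⁻¹ h⁻¹)
    coupling partner → decomposition product (k = 7.00 × 10⁻⁵ h⁻¹)

Spent catalyst stands at 69.9% of the catalyst charged in north-west and 16.2% in north-east. North-west ends with 4.48% of the substrate charge held, so the frozen odds give a share of 0.408; target per partner consumed is 0.387.

The neighbour with 0.0040 M of impurity holds 9.40%, so the odds give a share of 0.591, and with 15% of its partner left, a target of 30.0%. That flask gives 27.7%.

(The numbers in the tables stem from a simulated flask with constants of no real substance.)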